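(The readings come from a simulation with made-up constants, and the scatter is random.)

Each flask is charged with substrate and a little other conformer, and every percent below is counted on those two together, with partner added on top.

| flask | substrate | partner | other conformer | temperature | remark | time |
|---|---|---|---|---|---|---|
| cedar | 0.067 M | 1.3 equiv | 0.10 equiv | 0 °C | run made earlier |  |
| ash | 0.20 M | 1.3 equiv | 0.10 equiv | 0 °C | run made earlier |  |
| south | 0.10 M | 1.30 equiv | 0.100 equiv | 0 °C |  | 6.0 min |
| north-east | 0.10 M | 1.30 equiv | 0.100 equiv | 15 °C |  | 6.0 min |
| east | 0.10 M | 1.30 equiv | 0.100 equiv | 40 °C |  | 6.0 min |
| south-west | 0.10 M | 2.00 equiv | 0.100 equiv | 30 °C |  | 6.0 min |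
| west | 0.10 M | 0.330 equiv | 0.100 equiv | 40 °C |  | 6.0 min |
| north-west | 0.10 M | 1.30 equiv | 0.400 equiv | 0 °C |  | 6.0 min |

| run | time / s | target / % | substrate / % |
|---|---|---|---|
| cedar | 10.0 | 9 | 76 |
| cedar | 15.0 | 14 | 69 |
| cedar | 25.0 | 19 | 60 |
| cedar | 40.0 | 24 | 47 |
| cedar | 80.0 | 36 | 34 |
| ash | 10.0 | 22 | 56 |
| ash | 15.0 | 31 | 49 |
| ash | 25.0 | 36 | 34 |
| ash | 40.0 | 43 | 25 |
| ash | 80.0 | 49 | 13 |

(each reading ± 2 percentage points)

- in a conversion other conformer counts as not yet reacted
- the earlier runs do not show what temperature does; that part of a forecast is a guess

- the flasks put in order of amount of target, in percent of the substrate and other conformer together charged, best first, at 6.0 min (south / north-east / east / south-west / west / north-west)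
- the same order at 20 s (south / north-east / east / south-west / west / north-west)
- the amount of target, in percent of the substrate and other conformer together charged of the flask you put first, at 6.0 min
- the amount of target, in percent of the substrate and other conformer together charged of the flask you put last, at 6.0 min

One thing in the ash run looks wrong at first. Other conformer is 9.09% of the material charged, yet at the last reading 38.0% is neither target nor substrate. That gap is larger than the other conformer charged, so material has left substrate for something the readings do not show, and I take it to be a second product.

I assume this second route uses partner one for one, as the route to target does. If the two rates then stay in a steady ratio, dividing one by the other and integrating gives a straight line: target equals a constant times partner spent. I call that constant the target share, a selectivity: target made per partner spent. Taking other conformer as small by then, the last ash reading gives, as target over all that is not substrate, 56.3%. The cedar run gives 54.5%, level with it within the scatter, although cedar is more dilute.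

Now the charges. South has partner at 118% of its material, so the material is what can run short, and I reckon about 56.3% of target once it has reacted. West has partner at 30.0% of its material, which makes partner the limiting reagent there, and I reckon 16.9%. Both runs stand at 0 °C, so what heat does to the share is a guess, and I keep the share and let the warm flasks simply arrive sooner.

The forecast gives south > north-east > south-west > east > north-west > west at 6.0 min, with 55% first and 18% last, and south-west > east > north-east > south > west > north-west at 20 s, and says: “Warm flasks finish, but I guess selectivity slips with heat”.

The flasks give east > south-west > north-east > south > north-west > west at the asked time, with 80.3% first and 24.0% last, and east > south-west > north-east > west > south > north-west at the early reading.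

    substrate ⇌ other conformer (K = 0.0890, k = 0.0690 s⁻¹, Ea = 74.0 kJ mol⁻¹, ΔH = −6.00 kJ mol⁻¹)
    substrate + partner → target (k = 0.140 M⁻¹ s⁻¹, Ea = 53.0 kJ mol⁻¹)
    partner + other conformer → isomer of the product (k = 1.50 M⁻¹ s⁻¹, Ea = 35.0 kJ mol⁻¹)
    (constants at 0 °C)

In east, at 0.0370 min, substrate goes into target at 0.047 of the rate at which it passes into other conformer, that being the forward rate of the reversible step alone. The target share, as target over target plus isomer of the product at 6.00 min, is 80.3% in east, against 53.9% in south, and 56.3% was the reading from ash. Carried to the neighbour of east with 0.520 equiv of partner, where partner ends at 0%, the east share times the partner charge gives 37.9%, and that flask holds 37.9% of target.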